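I decided to follow one substrate molecule through the flask and to ask for two waits: how long it stays substrate, and how long it then lasts as target.

| flask | substrate | partner | catalyst | time |
|---|---|---|---|---|
| dawn | 0.600 M | 0.600 M | 0.0300 M |  |
| midnight | 0.600 M | 1.80 M | 0.0300 M |  |
| autumn | 0.600 M | 0.600 M | 0.0900 M |  |
| noon | 0.180 M | 0.180 M | 0.0300 M | 12 h |

| run | time / h | [target] / M |
|---|---|---|
| dawn run | 0.48 | 0.020 |
| dawn run | 0.76 | 0.056 |
| dawn run | 1.2 | 0.074 |
| dawn run | 1.9 | 0.073 |
| dawn run | 3.0 | 0.127 |
| dawn run | 4.8 | 0.189 |
| dawn run | 7.6 | 0.276 |
| dawn run | 12 | 0.293 |
| midnight run | 0.48 | 0.047 |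
| midnight run | 0.76 | 0.045 |
| midnight run | 1.2 | 0.060 |
| midnight run | 1.9 | 0.106 |
| midnight run | 3.0 | 0.161 |
| midnight run | 4.8 | 0.198 |
| midnight run | 7.6 | 0.283 |
| midnight run | 12 | 0.328 |
| autumn run | 0.48 | 0.058 |
| autumn run | 0.76 | 0.106 |
| autumn run | 1.2 | 0.169 |
| autumn run | 1.9 | 0.237 |
| autumn run | 3.0 | 0.314 |
| autumn run | 4.8 | 0.396 |
| autumn run | 7.6 | 0.411 |
| autumn run | 12 | 0.401 |

(scatter of a reading: 0.009 M)

- Overall: substrate + partner -> target, with catalyst as catalyst.
- Constant volume, constant temperature.
- Bound and free are read together.
- An order is taken over about fifteen percent of the charge, up and down.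

- how the opening rate goes with [partner] round the charge of the dawn run: the exponent of the rate at two percent of substrate gone to target
- how the opening rate goes with [catalyst] round the charge of the dawn run: the exponent of the rate at two percent of substrate gone to target
- target in the noon run at 12 h, as a share of the substrate charged

For the first wait I went to the autumn run, where the opening reads higher than in the dawn and midnight runs. It held 0.169 M of target at 1.2 h, and a pseudo-first-order fall of its 0.600 M of substrate turns that into a making wait of 3.63 h. The midnight run, with 3.00 times the partner of the dawn run, read 0.198 M at 4.8 h against 0.189 M for dawn, so I let partner drop out of the wait. I scaled the wait inversely with catalyst and assumed that it does not depend on the amount charged, which gave the noon run a making wait of 10.9 h.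

For the second wait I used the top of the autumn run, which read 0.396 M, 0.411 M and 0.401 M. By my first wait I reckoned 0.0738 M of substrate in the autumn run at 7.6 h, feeding target at 0.0204 M/h. I took a flat top to mean that target leaves as fast as it arrives, which makes the loss wait 20.2 h.

I carried that loss wait over to the noon run unchanged, and their ratio there, 0.539, I called the fork ratio, the making wait over the loss wait. A chain of two first-order steps with this ratio gave me 47.7% of the noon substrate as target at 12 h.

The forecast gave 0.15 for partner, 1 for catalyst and 46% for noon, reading the autumn top as “an equilibrium rather than catalyst death”. My share was higher than its 46%, and it rested on a loss instead.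

The flask gave 0.19 for partner, 0.96 for catalyst and 49.4% for noon.

    catalyst + substrate → catalyst-substrate complex (3.672 /M/h)
    catalyst-substrate complex + partner → target + catalyst (22.25 /M/h)
    target → decomposed product (0.04284 /h)

The noon run falls short of what its making wait offers through the turning of target into decomposed product, which costs it 17 percentage points. With the fork ratio at 0.539, my chain had put noon at 47.7%, and the flask gives 49.4%. With that turning taken away from the noon run the fork ratio is zero, so my making wait of 10.9 h gives 66.7% at 12 h, and that run stands at 65.9%.

All runs are simulated with constants of no real substance; noise was put on by code.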